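## Analysis of the target

1. Target 27 is a monocyclic 7,8-seco-jatrophane, and jatrophane numbering is used throughout. The only ring is the cyclopentane C15–C1–C2–C3–C4. C4 carries the enal arm C5=C6(CH3)–C7HO. C15 carries the arm C14(OAc)–C13(CH3)–C12=C11–C10(CH3)2–C9(=O)–C8H3.
2. There are six stereocentres, (2R,3S,4S,13R,14R,15R). On the ring, the C3 benzoate, the C4–C5 bond and the C15 acetate share one face as a contiguous all-cis O/C/O triad, while the C2 methyl group and the C15–C14 bond lie on the other face. In the chain, C13-CH3 and C14-OAc are anti, and C14/C15 form a fully acylated vicinal diol with a quaternary carbinol carbon.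
3. Both alkenes are E, and C11=C12 ends at the quaternary C10, which disfavours most olefinations at that site.
4. Several groups are sensitive:
   - Three esters of two kinds must be told apart, and the tertiary C15 hydroxyl is hard to acylate.
   - C3-OBz and C15-OAc are both β to C5, so any C5 carbonyl intermediate invites E1cB loss.
   - The enal is a Michael acceptor.
   - The 1,7-diene C5=C6/C11=C12 would close to a cyclohexene under metathesis conditions.
5. The hard part is the contiguous tetrad C4–C15–C14–C13. Half of it lies in the ring and half in the chain, and it must be set together with the contrasteric cis relation of C3-O to C4–C5.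
6. The plan exploits the fact that this tetrad is flanked on both sides by an E-alkene. O–C15–C4–C5=C6 and O–C14–C13–C12=C11 are therefore two homoallylic-alcohol retrons that meet at the C14–C15 bond. In the first retron O15 and C5 are cis on the cyclopentane, which is the signature of an intramolecular carbonyl-ene reaction closing the ring at C4–C15.

## Retrosynthetic reasoning

**27 ⇒ 25 (C7–H bonds).** The enal is the most fragile function and would not survive hydride, organometallic or Lewis-acid steps. It is taken back to the E-methyl group of the isobutenyl compound 25. This removes a stereodefined trisubstituted alkene from the problem, because C6 then carries two equal methyl groups. The forward reaction (via 26) is an allylic C–H oxidation. It must choose the trisubstituted C5=C6 alkene over C11=C12, and the methyl group trans to C4.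

**25 ⇒ 24 ⇒ 23 ⇒ 22 (three acyl–O or C–O bonds).**
- Both acetates come from diol 24 in one operation, which is possible only if the benzoate is already in place.
- The benzoate is introduced by SN2 displacement at C3 of 22, which has the opposite C3 configuration, and not by acylation.
- This choice turns the contrasteric cis C3-O/C4–C5 relation from a burden on the ring closure into the result of an inversion.

**22 ⇒ 21 ⇒ 11 + 20 (C13–C14).**
- The chain is cut inside the second homoallylic retron.
- The cut is not made at C11=C12, where the neopentyl position blocks olefination and where metathesis would close the 1,7-diene.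
- It is not made at C14–C15 either, where a secondary carbanion would be needed.
- The forward reaction joins aldehyde 11 to the α-chiral crotylsilane 20 with allylic transposition. It must set C13, C14 and the E-alkene at once.

**11 ⇒ 10 ⇒ 9 ⇒ 8 (C4–C15, key disconnection).**
- The first homoallylic retron is opened, so cyclopentanol 9 becomes the acyclic ε,ζ-unsaturated α-keto ester 8.
- The cut removes the only ring, the quaternary carbinol C15, the stereocentre C4 and the C5=C6 alkene.
- What remains is a chain with two stereocentres.
- The ester that activates the ketone is C14 itself, so no atom is wasted.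

**8 ⇒ 7 ⇒ 6 ⇒ 4 + 5 (C1=C15) and 4 ⇒ 3 ⇒ 1 + 2 (C2–C3).**
- The keto ester is traced through the α-hydroxy ester 7 to enoate 6.
- Cross-metathesis assembles 6 from 4 and acrylate 5, which brings in C15 and C14.
- The anti C2/C3 pair comes from one catalytic crotylboration of enal 1 with boronate 2.
- The anti series is chosen on purpose, because it lets both substituents sit on the convex face of the ene transition state.

**20 ⇒ 19 ⇒ 16 ⇒ 14 + 15 and 14 ⇒ 12 + 13 (C10–C11).** The quaternary C10 and the silyl-bearing stereocentre C11 are made together by a [3,3] shift of ester 16 (via 17 and 18). Chirality is transferred from the commercial alcohol 12.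

## Alternatives that were turned down

**Alternative 1 (textbook).**
- Disconnection: cut C14–C15 and C5=C6.
- Forward key step: cyclopentanone A1 would take up the side chain as the α-alkoxy organolithium made from stannane A2, adding anti to the C4 substituent. The enal would come from a stabilised-ylide Wittig reaction at C5.
- Reasons for rejection:
  - A1 is a β-benzoyloxy ketone whose C4–H is both α to the carbonyl and allylic. Loss of benzoate by E1cB and epimerisation to the more stable trans isomer are therefore built into the substrate.
  - A basic organolithium would enolise A1 rather than add to it.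
  - A1 already holds three contiguous ring stereocentres, so the ring problem is only postponed.
  - A2 needs its own two stereocentres and a ketone mask. The step count is higher, and C14/C15 are joined without any internal relay.

**Alternative 2.**
- Disconnection: cut C4–C15 in the all-carbon sense.
- Forward key step: the 1,6-enyne A3 would undergo an Alder-ene cycloisomerisation (Pd(OAc)2 with a phosphine) to the 1,4-diene A4. Syn-dihydroxylation of C14=C15 would follow.
- Reasons for rejection:
  - The ring closure itself is attractive, but OsO4 would have to choose one of three alkenes.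
  - It would also have to approach C15 from the face that carries C3-OBz and the C4 alkenyl group. Attack from the open face gives the wrong C15 and C14.
  - The carbonyl-ene reaction is the oxygen analogue that brings O15 in from the correct face by geometry, so the oxidation step is unnecessary.

**Alternative 3 (biomimetic).**
- Disconnection: add the C7–C8 bond.
- Forward key step: the 12-membered β-hydroxy ketone A5 would be opened by a retro-aldol reaction to the aldehyde and the methyl ketone.
- Reasons for rejection:
  - The precursor is more complex than the product. It has a strained macrocycle with two E-alkenes, one more stereocentre, and a ring closure next to a quaternary carbon.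
  - The basic retro-aldol conditions would meet three esters.
  - They would also generate a newly formed enal flanked by β-acyloxy groups.
  - The key step would therefore simplify nothing.

Key step: step 6

Assumption: (R)-TRIP is taken to deliver the crotyl group to the Re face of 1, as the closed transition-state model predicts. The enantiomeric acid would be used if the sense were opposite.

## Route

Step 1
Reactants: 1 (E)-4-methylpent-2-enal; 2 (E)-crotylboronic acid pinacol ester
Product: 3 (3R,4S,5E)-3,7-dimethylocta-1,5-dien-4-ol (anti; C2 as in 27, C3 opposite to 27)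
Conditions: (R)-TRIP [(R)-3,3'-bis(2,4,6-triisopropylphenyl)-1,1'-binaphthyl-2,2'-diyl hydrogen phosphate] (5 mol %), toluene, −30 °C; aqueous work-up
Reagents that add atoms: none
Why: Brønsted-acid-catalysed allylboration through a closed chair (Zimmerman–Traxler) transition state, in which the E-boronate gives the anti C2/C3 relation and the chiral acid, hydrogen-bonded to a boronate oxygen and the formyl hydrogen, should expose the Re face of 1. 1,2-Addition is inherent to the six-membered transition state, so the enal is not attacked in the conjugate sense.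

Step 2
Reactants: 3 (3R,4S,5E)-3,7-dimethylocta-1,5-dien-4-ol
Product: 4 tert-butyl{[(3R,4S,5E)-3,7-dimethylocta-1,5-dien-4-yl]oxy}dimethylsilane
Conditions: TBSCl, imidazole, DMF, rt
Reagents that add atoms: tert-butyldimethylsilyl chloride, CC(C)(C)[Si](C)(C)Cl
Why: Standard silyl ether formation. The group stands 180 °C, is a poor leaving group next to the alkene, and is a poor chelator, which keeps TiCl4 away from C3 in step 13.

Step 3
Reactants: 4 silyl ether of 3; 5 methyl acrylate
Product: 6 methyl (2E,4R,5S,6E)-5-(tert-butyldimethylsilyloxy)-4,8-dimethylnona-2,6-dienoate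
Conditions: Hoveyda–Grubbs second-generation catalyst RuCl2(H2IMes)(=CH-C6H4-2-O-i-Pr) (3 mol %), 5 (3 equiv), CH2Cl2, 40 °C
Reagents that add atoms: none
Why: Olefin cross-metathesis of a terminal alkene with an acrylate is product-selective and E-selective. The internal C4=C5 alkene lies between two branched carbons and should stay untouched, and the 1,4-diene cannot ring-close.

Step 4
Reactants: 6 dienoate
Product: 7 methyl (4R,5R,6E)-5-(tert-butyldimethylsilyloxy)-2-hydroxy-4,8-dimethylnon-6-enoate (both epimers at the carbinol carbon C15)
Conditions: Mn(dpm)3 (5 mol %), PhSiH3, O2 (1 atm), i-PrOH, 0 °C to rt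
Reagents that add atoms: dioxygen, O=O
Why: Mukaiyama-type reductive α-hydroxylation, in which a manganese hydride transfers a hydrogen atom to C1 of the enoate, O2 traps the ester-stabilised C15 radical, and the silane reduces the peroxide. The isolated 1,2-disubstituted alkene would give only an unstabilised secondary radical and should react far more slowly. The new centre is erased in step 5.

Step 5
Reactants: 7 α-hydroxy ester
Product: 8 methyl (4R,5R,6E)-5-(tert-butyldimethylsilyloxy)-4,8-dimethyl-2-oxonon-6-enoate
Conditions: Dess–Martin periodinane, CH2Cl2, 0 °C to rt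
Reagents that add atoms: none
Why: Dess–Martin oxidation of a secondary α-hydroxy ester. The near-neutral conditions avoid enolisation and self-aldol reaction of the α-keto ester.

Step 6
Reactants: 8 ε,ζ-unsaturated α-keto ester
Product: 9 methyl (1R,2S,3R,4R)-3-(tert-butyldimethylsilyloxy)-1-hydroxy-4-methyl-2-(2-methylprop-1-enyl)cyclopentane-1-carboxylate (ring C1 = C15, C2 = C4, C3 = C3, C4 = C2)
Conditions: toluene (0.02 M), BHT (cat.), sealed tube, 180 °C
Reagents that add atoms: none
Why: Concerted thermal intramolecular carbonyl-ene reaction (type 1, tether on the olefinic terminus), in which the C4=C5 π bond attacks the ketone carbon C15 of the electron-poor 1,2-dicarbonyl unit while the tertiary allylic C6–H passes to the ketone oxygen through a six-membered array, so that C4–C15 forms, the alkene moves to C5=C6 and the C15 hydroxyl appears in one event. The closest known reaction type is the uncatalysed ene cyclisation of ε,ζ-unsaturated α-keto esters to 2-alkenyl-1-hydroxycyclopentanecarboxylates. The only ring, C15–C1–C2–C3–C4, closes in a 5-exo mode with respect to both the C=O and the C=C bond. For C15 relative to C4, O15 and C5 both belong to the pericyclic six-ring, which can only be cis-fused to the nascent five-ring, so O15 and C5 must end up cis and the ester trans to C5. For C4/C15 relative to C2/C3, the anti-configured chain lets both the methyl and the silyloxy group sit on the convex face away from the ene array, with C3–H rather than C3–O next to C5–H, whereas attack on the other alkene face would place all four substituents cis. The substrate secures chemoselectivity, because it has one alkene, one allylic hydrogen that can reach the oxygen (C6–H, since C3–H lies in the tether) and only one activated carbonyl, and high dilution suppresses the bimolecular ene reaction. No E/Z issue arises because C6 carries two methyl groups.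

Step 7
Reactants: 9 cyclopentanol
Product: 10 methyl (1R,2S,3R,4R)-3-(tert-butyldimethylsilyloxy)-1-(methoxymethoxy)-4-methyl-2-(2-methylprop-1-enyl)cyclopentane-1-carboxylate
Conditions: MOMCl, i-Pr2NEt, NaI (cat.), 1,2-dichloroethane, 60 °C
Reagents that add atoms: chloromethyl methyl ether, COCCl
Why: O-Alkylation with a small, very reactive electrophile is the reliable way to cap a hindered tertiary alcohol. The acetal ether is a good chelator for step 13 and blocks the α-ketol rearrangement of the later α-oxy aldehyde.

Step 8
Reactants: 10 ester
Product: 11 (1R,2S,3R,4R)-3-(tert-butyldimethylsilyloxy)-1-(methoxymethoxy)-4-methyl-2-(2-methylprop-1-enyl)cyclopentane-1-carbaldehyde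
Conditions: i-Bu2AlH (1.2 equiv), toluene, −78 °C; aqueous work-up
Reagents that add atoms: none
Why: Partial ester reduction. The tetrahedral aluminium hemiacetal is held by chelation to the α-oxygen and by the neopentyl surroundings until work-up, so the reaction should stop at the aldehyde.

Step 9
Reactants: 12 (R)-but-3-yn-2-ol; 13 dimethyl(phenyl)silane
Product: 14 (2R,3E)-4-[dimethyl(phenyl)silyl]but-3-en-2-ol
Conditions: Pt2(dvtms)3 (dvtms = 1,3-divinyl-1,1,3,3-tetramethyldisiloxane, 0.1 mol %), P(t-Bu)3, THF, rt
Reagents that add atoms: none
Why: Platinum-catalysed alkyne hydrosilylation is a syn addition, and the bulky phosphine directs silicon to the terminal carbon to give the (E)-vinylsilane. The carbinol stereocentre is not touched.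

Step 10
Reactants: 14 vinylsilane alcohol; 15 2-methylpropanoyl chloride
Product: 16 (2R,3E)-4-[dimethyl(phenyl)silyl]but-3-en-2-yl 2-methylpropanoate
Conditions: pyridine, DMAP (cat.), CH2Cl2, 0 °C to rt
Reagents that add atoms: none
Why: Plain acylation of a secondary allylic alcohol, with no change at the stereocentre.

Step 11
Reactants: 16 allylic isobutyrate
Product: 19 (3S,4E)-3-[dimethyl(phenyl)silyl]-2,2-dimethylhex-4-enoic acid, via silyl ketene acetal 17 (not isolated), via trimethylsilyl ester 18 (not isolated)
Conditions: LiN(i-Pr)2, THF, −78 °C; Me3SiCl; to 60 °C; then 1 M HCl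
Reagents that add atoms: none
Why: Ireland–Claisen rearrangement through a chair with the carbinol methyl group equatorial. The suprafacial shift transfers the (R)-C–O stereocentre (C13) to the (S)-C–C stereocentre (C11) and gives the E-alkene, and it forges the quaternary C10 next to silicon. The symmetric dimethyl ketene acetal removes any enolate-geometry issue.

Step 12
Reactants: 19 acid
Product: 20 (4S,5E)-4-[dimethyl(phenyl)silyl]-3,3-dimethylhept-5-en-2-one
Conditions: MeLi (2.2 equiv), Et2O, −78 to 0 °C; then H2O
Reagents that add atoms: methyllithium, [Li]C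
Why: Addition of MeLi to a lithium carboxylate. The hindered geminal dialkoxide survives until work-up, so the reaction should stop at the methyl ketone.

Step 13
Reactants: 11 aldehyde; 20 crotylsilane
Product: 21 coupled alcohol, (2R,3R,4S,13R,14R,15R)-configured: 14-OH, 15-O-MOM, 3-O-TBS, isobutenyl on C4, complete C8–C14 arm
Conditions: TiCl4 (1.1 equiv), CH2Cl2, −78 °C, 11 precomplexed, then 20 (1.5 equiv); then H2O
Reagents that add atoms: none
Why: Hosomi–Sakurai addition of an enantioenriched α-chiral (E)-crotylsilane to a chelated α-alkoxy aldehyde. TiCl4 ties the aldehyde oxygen to the C15 ether oxygen (Cram chelate), so 20 must approach past C1H2 rather than past the substituted C4, which sets C14 (R), while the anti-SE2' course (C–Si antiperiplanar to the new bond, C11–H eclipsing the alkene) sets C13 (R) from C11 (S) and leaves E-C11=C12. Each partner fixes its own face, so the anti C13/C14 relation follows, and the ketone of 20 is far less electrophilic than the chelated aldehyde and could be reached by its own allylsilane only in a 5-endo mode.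

Step 14
Reactants: 21 coupled alcohol
Product: 22 3,14-diol (3R), 15-O-MOM
Conditions: HF·pyridine, pyridine, THF, 0 °C to rt
Reagents that add atoms: none
Why: Fluoride-driven cleavage of the silyl ether under buffered conditions. The acetal ether, the ketone and both alkenes are inert to it.

Step 15
Reactants: 22 3,14-diol
Product: 23 3-O-benzoate (3S, as in 27), 14-OH, 15-O-MOM
Conditions: PPh3, DIAD, PhCO2H, toluene, 0 °C to rt
Reagents that add atoms: benzoic acid, OC(=O)c1ccccc1
Why: Mitsunobu reaction, in which SN2 displacement of the C3 oxyphosphonium ion by benzoate inverts C3 to the configuration of 27 and installs the benzoate in the same operation. The C14 hydroxyl is wedged between the quaternary C15 and the branched C13 and should not be activated, and O15 is still an ether, so no neighbouring acyloxy group can intervene.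

Step 16
Reactants: 23 benzoate
Product: 24 14,15-diol 3-benzoate
Conditions: ZnBr2, n-PrSH, CH2Cl2, 0 °C
Reagents that add atoms: none
Why: Lewis-acid/thiol cleavage of the methoxymethyl ether by transacetalisation onto sulfur. It is fast for tertiary ethers and spares the benzoate, the ketone and the alkenes at short contact time.

Step 17
Reactants: 24 diol
Product: 25 14,15-diacetate 3-benzoate with isobutenyl on C4
Conditions: Ac2O (excess), DMAP, Et3N, CH2Cl2, 40 °C
Reagents that add atoms: acetic anhydride, CC(=O)OC(C)=O
Why: DMAP-catalysed acylation. The secondary C14 hydroxyl reacts first, and the tertiary C15 hydroxyl follows with excess reagent and gentle heating, so both acetates are set in one operation.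

Step 18
Reactants: 25 diacetate
Product: 27 CNP0489076.2 (target), via allylic alcohol 26 (not isolated)
Conditions: SeO2 (0.3 equiv), t-BuOOH, CH2Cl2, 0 °C to rt; then Dess–Martin periodinane, CH2Cl2, 0 °C
Reagents that add atoms: tert-butyl hydroperoxide, CC(C)(C)OO; selenium dioxide (oxygen relay), O=[Se]=O
Why: Riley allylic oxidation, in which the ene reaction of SeO2 at the more electron-rich trisubstituted alkene and the following [2,3]-sigmatropic shift oxidise the methyl group trans to C4 (E-selective), and the Dess–Martin stage brings all material to the enal. The hindered 1,2-disubstituted C11=C12 alkene and the methyl ketone react much more slowly at room temperature.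

## Compound list

1 | (E)-4-methylpent-2-enal | CC(C)/C=C/C=O | starting material
2 | (E)-crotylboronic acid pinacol ester | C/C=C/CB1OC(C)(C)C(C)(C)O1 | starting material
3 | (3R,4S,5E)-3,7-dimethylocta-1,5-dien-4-ol | C=C[C@@H](C)[C@@H](O)/C=C/C(C)C | intermediate
4 | tert-butyldimethylsilyl ether of 3 | C=C[C@@H](C)[C@@H](O[Si](C)(C)C(C)(C)C)/C=C/C(C)C | intermediate
5 | methyl acrylate | C=CC(=O)OC | starting material
6 | methyl (2E,4R,5S,6E)-5-(tert-butyldimethylsilyloxy)-4,8-dimethylnona-2,6-dienoate | COC(=O)/C=C/[C@@H](C)[C@@H](O[Si](C)(C)C(C)(C)C)/C=C/C(C)C | intermediate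
7 | methyl (4R,5R,6E)-5-(tert-butyldimethylsilyloxy)-2-hydroxy-4,8-dimethylnon-6-enoate (epimers at the carbinol carbon) | COC(=O)C(O)C[C@@H](C)[C@@H](O[Si](C)(C)C(C)(C)C)/C=C/C(C)C | intermediate
8 | methyl (4R,5R,6E)-5-(tert-butyldimethylsilyloxy)-4,8-dimethyl-2-oxonon-6-enoate | COC(=O)C(=O)C[C@@H](C)[C@@H](O[Si](C)(C)C(C)(C)C)/C=C/C(C)C | intermediate
9 | methyl (1R,2S,3R,4R)-3-(tert-butyldimethylsilyloxy)-1-hydroxy-4-methyl-2-(2-methylprop-1-enyl)cyclopentane-1-carboxylate | COC(=O)[C@@]1(O)C[C@@H](C)[C@@H](O[Si](C)(C)C(C)(C)C)[C@@H]1C=C(C)C | intermediate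
10 | methoxymethyl ether of 9 | COC(=O)[C@@]1(OCOC)C[C@@H](C)[C@@H](O[Si](C)(C)C(C)(C)C)[C@@H]1C=C(C)C | intermediate
11 | (1R,2S,3R,4R)-3-(tert-butyldimethylsilyloxy)-1-(methoxymethoxy)-4-methyl-2-(2-methylprop-1-enyl)cyclopentane-1-carbaldehyde | O=C[C@@]1(OCOC)C[C@@H](C)[C@@H](O[Si](C)(C)C(C)(C)C)[C@@H]1C=C(C)C | intermediate
12 | (R)-but-3-yn-2-ol | C[C@@H](O)C#C | starting material
13 | dimethyl(phenyl)silane | C[SiH](C)c1ccccc1 | starting material
14 | (2R,3E)-4-[dimethyl(phenyl)silyl]but-3-en-2-ol | C[C@@H](O)/C=C/[Si](C)(C)c1ccccc1 | intermediate
15 | 2-methylpropanoyl chloride | CC(C)C(=O)Cl | starting material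
16 | (2R,3E)-4-[dimethyl(phenyl)silyl]but-3-en-2-yl 2-methylpropanoate | CC(C)C(=O)O[C@H](C)/C=C/[Si](C)(C)c1ccccc1 | intermediate
17 | trimethylsilyl ketene acetal of 16 | CC(C)=C(O[Si](C)(C)C)O[C@H](C)/C=C/[Si](C)(C)c1ccccc1 | intermediate
18 | trimethylsilyl ester of 19 | C/C=C/[C@H]([Si](C)(C)c1ccccc1)C(C)(C)C(=O)O[Si](C)(C)C | intermediate
19 | (3S,4E)-3-[dimethyl(phenyl)silyl]-2,2-dimethylhex-4-enoic acid | C/C=C/[C@H]([Si](C)(C)c1ccccc1)C(C)(C)C(=O)O | intermediate
20 | (4S,5E)-4-[dimethyl(phenyl)silyl]-3,3-dimethylhept-5-en-2-one | C/C=C/[C@H]([Si](C)(C)c1ccccc1)C(C)(C)C(C)=O | intermediate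
21 | coupled alcohol (2R,3R,4S,13R,14R,15R): 14-OH, 15-O-MOM, 3-O-TBS | O[C@H]([C@H](C)/C=C/C(C)(C)C(C)=O)[C@@]1(OCOC)C[C@@H](C)[C@@H](O[Si](C)(C)C(C)(C)C)[C@@H]1C=C(C)C | intermediate
22 | 3,14-diol (3R), 15-O-MOM | O[C@H]([C@H](C)/C=C/C(C)(C)C(C)=O)[C@@]1(OCOC)C[C@@H](C)[C@@H](O)[C@@H]1C=C(C)C | intermediate
23 | 3-O-benzoate (3S), 14-OH, 15-O-MOM | O[C@H]([C@H](C)/C=C/C(C)(C)C(C)=O)[C@@]1(OCOC)C[C@@H](C)[C@H](OC(=O)c2ccccc2)[C@@H]1C=C(C)C | intermediate
24 | 14,15-diol 3-benzoate | O[C@H]([C@H](C)/C=C/C(C)(C)C(C)=O)[C@@]1(O)C[C@@H](C)[C@H](OC(=O)c2ccccc2)[C@@H]1C=C(C)C | intermediate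
25 | 14,15-diacetate 3-benzoate, isobutenyl on C4 | CC(=O)O[C@H]([C@H](C)/C=C/C(C)(C)C(C)=O)[C@@]1(OC(C)=O)C[C@@H](C)[C@H](OC(=O)c2ccccc2)[C@@H]1C=C(C)C | intermediate
26 | (5E)-C7 allylic alcohol | CC(=O)O[C@H]([C@H](C)/C=C/C(C)(C)C(C)=O)[C@@]1(OC(C)=O)C[C@@H](C)[C@H](OC(=O)c2ccccc2)[C@@H]1/C=C(\C)CO | intermediate
27 | CNP0489076.2, (2R,3S,4S,13R,14R,15R) | CC(=O)O[C@H]([C@H](C)/C=C/C(C)(C)C(C)=O)[C@@]1(OC(C)=O)C[C@@H](C)[C@H](OC(=O)c2ccccc2)[C@@H]1/C=C(\C)C=O | target

## Step count and least certain steps

Total step count: 18. Longest linear sequence: 14 steps (steps 1–8 and 13–18). The silane branch takes 4 steps (steps 9–12).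

**Step 6 (key step).**
- The ene reaction may be too slow, because the allylic silyloxy group inductively deactivates the 1,2-disubstituted alkene.
- Enolisation, decarbonylation or a bimolecular ene reaction of the keto ester could then compete at 180 °C.
- Facial selectivity may also erode at that temperature.
- Fallback, from 8 and back at 9: the same C4–C15 bond would be made photochemically and stepwise. Irradiation of 8 (365 nm, benzene, rt) should give the cis-fused 2-oxabicyclo[3.2.0]heptane oxetane F1, by an intramolecular Paternò–Büchi reaction of the excited keto carbonyl in the fused orientation. BF3·OEt2 (CH2Cl2, −78 °C) should then ionise only the C5–O bond, since the ester disfavours positive charge at C15. Loss of the C6 proton gives 9.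

**Step 13.**
- TiCl4 may cleave the methoxymethyl group or let it take part.
- Addition through a non-chelated (Felkin–Anh) array may lower the facial selectivity at C14.
- A 1,2-silyl shift with ring closure to a tetrahydrofuran, or protodesilylation, may consume the silane.
- Fallback, from 9 and back at 24: the chelate is replaced by a covalent ring.
  - Saponification (LiOH, THF/H2O) gives the hydroxy acid F2.
  - 2,2-Dimethoxypropane with PPTS closes the spiro-dioxolanone F3.
  - Reductive acetylation (i-Bu2AlH, −78 °C; then Ac2O, pyridine, DMAP) gives the 4-acetoxy-1,3-dioxolane F4.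
  - With BF3·OEt2, the cyclic oxocarbenium ion is attacked by 20 from the C1H2 side, which is the same sense as the chelate, to give the acetonide F5.
  - HF·pyridine frees the C3 alcohol F6, and the Mitsunobu reaction of step 15 gives the C3 benzoate F7.
  - Aqueous acetic acid then removes the acetonide to give 24.

**Step 15.**
- Backside attack at C3 has to pass the C4 alkenyl group, so displacement may be slow.
- E2 elimination toward C2, which has an antiperiplanar hydrogen, may take over.
- Activation of the C14 hydroxyl is a lesser risk.
- Fallback, from 22 and back at 23: inversion and acylation are separated (Lattrell–Dax inversion). Tf2O/pyridine at −20 °C should convert the less hindered hydroxyl into the C3 triflate F8. The small, weakly basic nucleophile Bu4NNO2 (toluene, rt, hydrolytic work-up) should give the inverted 3β-alcohol F9. BzCl/DMAP then acylates F9 at C3 to give 23.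

**Step 18.**
- The oxidation may stall because neighbouring ester groups screen the alkene.
- Forcing it may cause α-oxidation of the methyl ketone, oxidation at C13, or over-oxidation.
- Fallback, from 25 and back at 27: C–H oxidation is replaced by cleavage and olefination. OsO4 (cat.)/NaIO4 with 2,6-lutidine (dioxane/H2O) should cleave the more electron-rich trisubstituted alkene to the C5 aldehyde F10. F10 is taken without purification into a neutral Wittig reaction with 2-(triphenylphosphoranylidene)propanal (toluene, 60 °C) to give 27. The absence of base limits β-elimination of the acyloxy groups.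

**Step 4.**
- Hydrogen-atom transfer may also reach the isolated alkene.
- The C15 radical may be reduced before O2 traps it.
- Fallback, from 6 and back at 7: radical chemistry is replaced by polar chemistry. Conjugate reduction with [(Ph3P)CuH]6 (toluene, rt) gives the saturated ester F11. Enolisation with KN(SiMe3)2 (THF, −78 °C) and hydroxylation with 2-(phenylsulfonyl)-3-phenyloxaziridine (Davis oxidation) then give 7.

## Further compounds

F1 | step 6 | cis-fused oxetane, methyl 2-oxabicyclo[3.2.0]heptane-1-carboxylate with 3-isopropyl, 5-silyloxy and 6-methyl groups | COC(=O)[C@@]12C[C@@H](C)[C@@H](O[Si](C)(C)C(C)(C)C)[C@@H]1[C@@H](C(C)C)O2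
F2 | step 13 | hydroxy acid from 9 | OC(=O)[C@@]1(O)C[C@@H](C)[C@@H](O[Si](C)(C)C(C)(C)C)[C@@H]1C=C(C)C
F3 | step 13 | spiro-2,2-dimethyl-1,3-dioxolan-4-one | O=C1OC(C)(C)O[C@@]12C[C@@H](C)[C@@H](O[Si](C)(C)C(C)(C)C)[C@@H]2C=C(C)C
F4 | step 13 | spiro-4-acetoxy-2,2-dimethyl-1,3-dioxolane (epimers at C14) | CC(=O)OC1OC(C)(C)O[C@@]12C[C@@H](C)[C@@H](O[Si](C)(C)C(C)(C)C)[C@@H]2C=C(C)C
F5 | step 13 | 14,15-acetonide of the coupled product, 3-O-TBS | CC(=O)C(C)(C)/C=C/[C@@H](C)[C@H]1OC(C)(C)O[C@@]12C[C@@H](C)[C@@H](O[Si](C)(C)C(C)(C)C)[C@@H]2C=C(C)C
F6 | step 13 | 14,15-acetonide, free C3 alcohol (3R) | CC(=O)C(C)(C)/C=C/[C@@H](C)[C@H]1OC(C)(C)O[C@@]12C[C@@H](C)[C@@H](O)[C@@H]2C=C(C)C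
F7 | step 13 | 14,15-acetonide, C3 benzoate (3S) | CC(=O)C(C)(C)/C=C/[C@@H](C)[C@H]1OC(C)(C)O[C@@]12C[C@@H](C)[C@H](OC(=O)c3ccccc3)[C@@H]2C=C(C)C
F8 | step 15 | C3 triflate of 22 | O[C@H]([C@H](C)/C=C/C(C)(C)C(C)=O)[C@@]1(OCOC)C[C@@H](C)[C@@H](OS(=O)(=O)C(F)(F)F)[C@@H]1C=C(C)C
F9 | step 15 | inverted 3β-alcohol (C3 epimer of 22) | O[C@H]([C@H](C)/C=C/C(C)(C)C(C)=O)[C@@]1(OCOC)C[C@@H](C)[C@H](O)[C@@H]1C=C(C)C
F10 | step 18 | C5 aldehyde | CC(=O)O[C@H]([C@H](C)/C=C/C(C)(C)C(C)=O)[C@@]1(OC(C)=O)C[C@@H](C)[C@H](OC(=O)c2ccccc2)[C@@H]1C=O
F11 | step 4 | methyl (4R,5R,6E)-5-(tert-butyldimethylsilyloxy)-4,8-dimethylnon-6-enoate | COC(=O)CC[C@@H](C)[C@@H](O[Si](C)(C)C(C)(C)C)/C=C/C(C)C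
A1 | alternative 1 | 3-benzoyloxy-4-methyl-2-(2-methylprop-1-enyl)cyclopentanone, configured as in 27 | O=C1C[C@@H](C)[C@H](OC(=O)c2ccccc2)[C@@H]1C=C(C)C
A2 | alternative 1 | C14 tributylstannane of the side chain, 14-O-MOM, C9 ethylene ketal | COCO[C@H]([C@H](C)/C=C/C(C)(C)C1(C)OCCO1)[Sn](CCCC)(CCCC)CCCC
A3 | alternative 2 | acyclic 1,6-enyne (C14≡C15, C4=C5) | CC(=O)C(C)(C)/C=C/[C@@H](C)C#CC[C@@H](C)[C@H](OC(=O)c1ccccc1)/C=C/C(C)C
A4 | alternative 2 | alkylidenecyclopentane 1,4-diene (C14=C15, C13 cis to C1) | CC(=O)C(C)(C)/C=C/[C@@H](C)/C=C1\C[C@@H](C)[C@H](OC(=O)c2ccccc2)[C@@H]1C=C(C)C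
A5 | alternative 3 | 7-hydroxy-9-oxo-jatropha-5,11-diene triester (12-membered ring, C7 undefined) | CC(=O)O[C@@H]1[C@H](C)/C=C/C(C)(C)C(=O)CC(O)/C(C)=C/[C@H]2[C@@H](OC(=O)c3ccccc3)[C@H](C)C[C@]12OC(C)=O
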